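3.15 to one: that is how capture by partner stands against loss to side product for intermediate at the start of blue. The flasks below differ in heat, and we ask which holds the most target.

| setting | green | teal | blue | grey |
|---|---|---|---|---|
| starting material | 0.055 M | 0.055 M | 0.055 M | 0.055 M |
| partner | 0.0578 M | 0.0578 M | 0.0578 M | 0.0578 M |
| temperature | 120 °C |  | 100 °C | 140 °C |
| time | 20 min | 20 min | 20 min | 20 min |
| remark |  | at 100 °C until 4.0 min, from then on at 140 °C |  |  |

- the best flask by amount of target, in percent of the starting material charged; "all alike" if 1.5 percentage points covers them all (green / teal / blue / grey / all alike)
- amount of target at the end, in percent of the starting material charged, green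
- amount of target at the end, in percent of the starting material charged, teal
- amount of target at the end, in percent of the starting material charged, blue
- amount of target at the end, in percent of the starting material charged, grey

- percent here means starting material units held: one homo product or homo dimer counts as two
- what is said of target includes crystals
- two of one species on the left: rate k times its square, two consumed each time
- crystals is a solid; its amount is given per volume of the solution
- the constants hold at 100 °C; other temperatures follow from the activation energies

    starting material → intermediate (k1 = 0.77 min⁻¹, Ea1 = 114 kJ mol⁻¹)
    partner + intermediate → target (k2 = 12 L mol⁻¹ min⁻¹, Ea2 = 76.0 kJ mol⁻¹)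
    2 intermediate → homo product (k3 = 8.9 L mol⁻¹ min⁻¹, Ea3 = 79.0 kJ mol⁻¹)
    crystals ⇌ target, rate k4*(cs4 - [target]) while solid is left; crystals form when [target] > cs4 (cs4 = 26 mM, k4 = 37 min⁻¹)
    2 starting material → homo dimer (k5 = 0.0024 L mol⁻¹ min⁻¹, Ea5 = 72.0 kJ mol⁻¹)
    intermediate → side product (k6 = 0.22 min⁻¹, Ea6 = 119 kJ mol⁻¹)
    (constants at 100 °C)

We climb the time scales in blue, fastest first. Crystals answer in 0.0270 min, which is faster than release of intermediate at 1.30 min. That step only moves target between solution and solid, and we count both, so we take it as done and set it aside. Homo coupling takes 1.02 min if the whole charge stood as intermediate, and it slows as [intermediate] falls. Then comes capture, at 1.44 min with partner at its charge, close to release. Loss takes 4.55 min, slower than capture. Homo dimer needs 3790 min, far slower than release, so we drop it.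

Capture and loss both run in [intermediate] to the first power, so it cancels in their ratio. At a fixed temperature, target gained per side product gained is the capture constant over the loss constant, times [partner]. The quotient of the two constants, 54.5 L mol⁻¹ in blue, we call the capture ratio, a selectivity factor. Partner falls by capture, so summing gives a rule: the natural logarithm of charged partner over [partner] equals the capture ratio times [side product]. It holds at fixed temperature, however [intermediate] and homo product move.

From blue to grey capture speeds up 11 times and loss 41 times, so grey has a capture ratio of 14.3 L mol⁻¹, and its start stands at 0.824 to one. On this start we expect more target in blue than in grey. We get no target figure this way; the homo product's share needs [intermediate] through time.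

The forecast puts blue first at 54.5%, then teal at 50%, green at 43.6% and grey at 33.6%, concluding “Cold is therefore best”. Our order of blue over grey is the same, but we commit to no figures.

The simulation gives blue first, at 54.5%, with teal 50.1%, green 43.7% and grey 33.6%. By 4.00 min in blue, release had 95% of its turnover up to the end behind it and loss 77%. In blue, intermediate stood at 0% at 20.0 min. With side product at 24.4%, the capture ratio gives 48.2% of partner left in blue, and the flask holds 48%. In grey, side product at 49.1% gives 68.0%, and the flask holds 68%. Blue's charge run at 75 °C holds 33.9% target at 20.0 min, with 33% of the starting material still there.

The rate constants are assumed; the result is computed.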